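**Plan**

1. Locants: ring carbons C1 (quaternary; CH3 and 4-methylpent-3-enyl), C2=C3, C4 (ester), C5 (CH3, OH), C6=C7, C8 (C=O), C9 (bears C9′H2OH), C10, C11.
2. First cut, C8–C9: the ketone carbon C8 and the hydroxymethyl oxygen O9′ are 1,3-related through sp2 C9 (O9′–C9′H2–C9–C8=O), so the 2-(hydroxymethyl)enone is a masked allylic ester. The 11-membered carbocycle is therefore stored as a 13-membered lactone (C8 acylating O9′, Br on C9) that contracts by two atoms through an O-to-C acyl shift.
3. Further cuts: C6=C7 of the lactone (intramolecular Z-selective HWE), the C4–O ester bond (epoxide opening by senecioic acid), C3–C4 (Sonogashira), C9=C10 (bromo-Wittig) and C1–C2 (allylic substitution on geranyl phosphate).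
4. Forward: acyclic chain from geraniol, then the 13-membered lactone (closed at C6=C7), then the 11-membered carbocycle by ring contraction; no other ring is made.
5. Stereochemistry: C1 from a copper-catalysed enantioselective allylic substitution; C4 and C5 together from one Sharpless epoxidation followed by invertive opening at C4; Z-C9=C10 from the bromo-Wittig step (bromine replaced with retention), Z-C2=C3 from Lindlar reduction, Z-C6=C7 from the diaryl-phosphonate olefination.

Key step: step 16

Assumption: the target is treated as the open γ-hydroxy enone that is drawn; a transannular hemiketal tautomer (O5 onto C8) may coexist and is not handled separately.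

**Route**

Step 1
Reactants: 1 geraniol
Product: 2 geranyl diethyl phosphate
Conditions: ClP(O)(OEt)2, pyridine, CH2Cl2, 0 °C to rt
Reagents that add atoms: diethyl chlorophosphate, CCOP(=O)(Cl)OCC
Why: Standard O-phosphorylation of a primary allylic alcohol; no stereocentre is involved and the E-alkene is retained.

Step 2
Reactants: 2 geranyl diethyl phosphate; 3 ethynyltrimethylsilane
Product: 5 (3S)-3-ethenyl-3,7-dimethyl-1-(trimethylsilyl)oct-6-en-1-yne, via alkynylalane 4 (not isolated)
Conditions: 3, i-Bu2AlH, Et3N (cat.), hexanes, rt; then 2, CuCl2·2H2O (cat.), chiral sulfonate-bearing imidazolinium salt (NHC precursor, cat.), THF, −30 °C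
Reagents that add atoms: none
Why: NHC–copper-catalysed SN2′-selective enantioselective allylic substitution of a trisubstituted E-allylic phosphate by an alkynylaluminium, a reaction type established for all-carbon quaternary centres bearing vinyl and alkynyl groups; the chiral NHC–Cu complex differentiates the alkene faces and sets C1, the ligand enantiomer that delivers S being used.

Step 3
Reactants: 5 (3S)-3-ethenyl-3,7-dimethyl-1-(trimethylsilyl)oct-6-en-1-yne
Product: 8 (3S)-3-ethynyl-3,7-dimethyloct-6-en-1-ol, via borane adduct 6 (not isolated), via silylated alkynol 7 (not isolated)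
Conditions: 9-BBN, THF, 0 °C to rt; then NaOH, H2O2, MeOH/H2O, 0 °C to rt
Reagents that add atoms: hydrogen peroxide, OO
Why: Hydroboration–oxidation: 9-BBN adds anti-Markovnikov to the monosubstituted vinyl group far faster than to the trisubstituted alkene or the silylated alkyne, and the alkaline methanolic work-up that oxidises the C–B bond should also cleave the alkynyl C–Si bond; C1 is untouched.

Step 4
Reactants: 8 (3S)-3-ethynyl-3,7-dimethyloct-6-en-1-ol
Product: 9 (3S)-3-ethynyl-3,7-dimethyloct-6-enal
Conditions: Dess–Martin periodinane, NaHCO3, CH2Cl2, 0 °C to rt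
Reagents that add atoms: none
Why: Dess–Martin oxidation of a primary alcohol to the aldehyde under buffered conditions; the α-carbon is a CH2 next to the quaternary centre, so nothing can epimerise.

Step 5
Reactants: 9 (3S)-3-ethynyl-3,7-dimethyloct-6-enal; 10 ethyl (triphenylphosphoranylidene)acetate
Product: 12 ethyl (2Z,5S)-2-bromo-5-ethynyl-5,9-dimethyldeca-2,8-dienoate, via bromo ylide 11 (not isolated)
Conditions: 10, NBS, CH2Cl2, −20 °C; then 9, K2CO3, rt
Reagents that add atoms: N-bromosuccinimide, BrN1C(=O)CCC1=O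
Why: One-pot ylide bromination and Wittig olefination: the stabilised α-bromo ylide should give mainly the alkene with the ester trans to the alkyl chain, i.e. the (Z)-2-bromo-enoate with bromine cis to C11, the geometry later carried into C9=C10.

Step 6
Reactants: 12 ethyl (2Z,5S)-2-bromo-5-ethynyl-5,9-dimethyldeca-2,8-dienoate
Product: 13 (2Z,5S)-2-bromo-5-ethynyl-5,9-dimethyldeca-2,8-dien-1-ol
Conditions: i-Bu2AlH, CH2Cl2, −78 °C; aqueous Rochelle salt
Reagents that add atoms: none
Why: DIBAL-H 1,2-reduction of an α-bromo-α,β-unsaturated ester to the allylic alcohol at low temperature; the alkenyl bromide, the alkene geometry and the terminal alkyne are retained.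

Step 7
Reactants: 13 (2Z,5S)-2-bromo-5-ethynyl-5,9-dimethyldeca-2,8-dien-1-ol; 14 (diphenoxyphosphoryl)acetic acid
Product: 15 (2Z,5S)-2-bromo-5-ethynyl-5,9-dimethyldeca-2,8-dien-1-yl (diphenoxyphosphoryl)acetate
Conditions: EDC·HCl (1-ethyl-3-(3-dimethylaminopropyl)carbodiimide hydrochloride), DMAP (cat.), CH2Cl2, 0 °C to rt
Reagents that add atoms: none
Why: Carbodiimide (Steglich-type) esterification of the only hydroxyl group; it installs the diaryl phosphonoacetate for the later Z-selective olefination and makes O9′ the future lactone oxygen, so no protecting group is spent on it.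

Step 8
Reactants: 16 prop-2-yn-1-ol
Product: 18 (2E)-3-iodo-2-methylprop-2-en-1-ol, via alkenylalane 17 (not isolated)
Conditions: Me3Al, Cp2ZrCl2 (cat.), CH2Cl2, 0 °C to rt; then I2, THF, −30 to 0 °C
Reagents that add atoms: trimethylaluminium, C[Al](C)C; iodine, II
Why: Zirconium-catalysed carboalumination of the alkyne (Negishi) adds CH3 and Al syn with Al at the terminus, and iodinolysis with retention gives the E-iodoalkenol.

Step 9
Reactants: 15 (2Z,5S)-2-bromo-5-ethynyl-5,9-dimethyldeca-2,8-dien-1-yl (diphenoxyphosphoryl)acetate; 18 (2E)-3-iodo-2-methylprop-2-en-1-ol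
Product: 19 (2Z,5S)-2-bromo-5-[(3E)-5-hydroxy-4-methylpent-3-en-1-yn-1-yl]-5,9-dimethyldeca-2,8-dien-1-yl (diphenoxyphosphoryl)acetate
Conditions: Pd(PPh3)2Cl2 (cat.), CuI (cat.), Et3N, THF, rt
Reagents that add atoms: none
Why: Sonogashira coupling: oxidative addition of zerovalent palladium to the alkenyl iodide is much faster at room temperature than to the hindered trisubstituted alkenyl bromide, and the coupling proceeds with retention of the E geometry.

Step 10
Reactants: 19 enynol
Product: 20 (2Z,5S)-2-bromo-5-{[(2R,3R)-3-(hydroxymethyl)-3-methyloxiran-2-yl]ethynyl}-5,9-dimethyldeca-2,8-dien-1-yl (diphenoxyphosphoryl)acetate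
Conditions: Ti(OiPr)4, D-(−)-diisopropyl tartrate, t-BuOOH, 4 Å MS, CH2Cl2, −20 °C
Reagents that add atoms: tert-butyl hydroperoxide, CC(C)(C)OO
Why: Sharpless asymmetric epoxidation of the only free allylic alcohol (E-trisubstituted, a favourable substrate class); the titanium–D-tartrate complex delivers oxygen to one face of C4=C5 and sets both epoxide carbons (2R,3R), the sense that leads to 4S,5R after step 11.

Step 11
Reactants: 20 epoxy alcohol; 21 3-methylbut-2-enoic acid
Product: 22 (2Z,5S)-2-bromo-5-[(3S,4R)-4,5-dihydroxy-4-methyl-3-(3-methylbut-2-enoyloxy)pent-1-yn-1-yl]-5,9-dimethyldeca-2,8-dien-1-yl (diphenoxyphosphoryl)acetate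
Conditions: Ti(OiPr)4 (1.5 equiv), 21 (1.5 equiv), CH2Cl2, 0 °C to rt
Reagents that add atoms: none
Why: Titanium isopropoxide-mediated opening of a 2,3-epoxy alcohol by a carboxylic acid: chelation of titanium between the C6 alkoxide and the epoxide oxygen directs the carboxylate to the distal epoxide carbon (C4, which is also propargylic and not tertiary) with inversion, setting C4 as S, leaving C5 (R) untouched and installing the senecioate without a protecting group.

Step 12
Reactants: 22 diol senecioate
Product: 23 bis(triethylsilyl) ether of 22 (O5 and O6 silylated)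
Conditions: TESOTf, 2,6-lutidine, CH2Cl2, −78 to 0 °C
Reagents that add atoms: triethylsilyl trifluoromethanesulfonate, CC[Si](CC)(CC)OS(=O)(=O)C(F)(F)F
Why: Silyl triflate and 2,6-lutidine silylate both the primary and the hindered tertiary hydroxyl group; masking O5 prevents later translactonisation of the Z-enoate to a butenolide and stops acyl migration.

Step 13
Reactants: 23 bis(triethylsilyl) ether
Product: 24 (2Z,5S)-2-bromo-5-[(1Z,3S,4R)-4-methyl-3-(3-methylbut-2-enoyloxy)-4,5-bis(triethylsilyloxy)pent-1-en-1-yl]-5,9-dimethyldeca-2,8-dien-1-yl (diphenoxyphosphoryl)acetate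
Conditions: H2 (1 atm), Pd/CaCO3 poisoned with Pb(OAc)2 (Lindlar catalyst), quinoline, EtOAc, rt
Reagents that add atoms: none
Why: Lindlar semi-hydrogenation: syn delivery of H2 on the poisoned palladium surface gives the Z-C2=C3 alkene, and the deactivated catalyst is expected to leave the alkenyl bromide, the trisubstituted alkenes and the conjugated ester alone.

Step 14
Reactants: 24 Z-alkene
Product: 25 C6 aldehyde, (2Z,5S)-2-bromo-5-[(1Z,3S,4S)-4-methyl-3-(3-methylbut-2-enoyloxy)-5-oxo-4-(triethylsilyloxy)pent-1-en-1-yl]-5,9-dimethyldeca-2,8-dien-1-yl (diphenoxyphosphoryl)acetate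
Conditions: (COCl)2, DMSO, CH2Cl2, −78 to −40 °C; then Et3N, −78 to 0 °C
Reagents that add atoms: none
Why: Swern conditions oxidise primary triethylsilyl ethers directly to aldehydes while tertiary silyl ethers are inert, so the C6 aldehyde is unveiled in one operation; its α-carbon is quaternary and cannot epimerise (the descriptor at C5 changes only because the CIP ranking changes).

Step 15
Reactants: 25 C6 aldehyde
Product: 26 13-membered lactone (ring: O9′, C9′H2, C9(Br)=C10, C11, C1, Z-C2=C3, C4, C5, Z-C6=C7, C8(=O))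
Conditions: NaH, THF, 0 °C to rt, slow addition, high dilution (about 1 mM)
Reagents that add atoms: none
Why: Intramolecular Horner–Wadsworth–Emmons reaction of a diaryl phosphonoacetate (Ando variant), whose fast, irreversible oxaphosphetane collapse favours Z-enoates and is a known way to close Z-configured macrolactones of this size; it closes the 13-membered ring and sets Z-C6=C7.

Step 16
Reactants: 26 13-membered lactone
Product: 29 triethylsilyl ether of the target (11-membered trienone; O5 silylated), via vinyllithium 27 (not isolated), via oxetanolate 28 (not isolated)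
Conditions: t-BuLi (2.1 equiv), THF/Et2O/pentane, −105 °C, then to −40 °C; AcOH, −78 °C
Reagents that add atoms: none
Why: Proposed new method: Br–Li exchange on the alkenyl bromide, which is much faster than t-BuLi addition to either ester at this temperature, gives vinyllithium 27, whose carbanionic C9 sits three atoms from the lactone carbonyl carbon (C9–C9′H2–O–C8) and adds to it through a four-centre transition state to the fused oxetanolate 28; strain-driven collapse of 28 expels the primary alkoxide, so the acyl carbon moves from O9′ to C9 and the O9′–C9′H2 unit leaves the ring (13 to 11 atoms). The closest known reaction types are the anionic Fries 1,3 O-to-C acyl shift of ortho-lithiated aryl esters, Parham-type halogen–lithium exchange-initiated intramolecular acylations and SmI2-mediated O-to-C acyl transfers of haloalkyl esters. The 11-membered carbocycle is closed in the C8–C9 bond-forming event, a 4-exo-trig addition with respect to the transient oxetane (formally 11-exo-trig for the carbocycle), so no end-to-end macrocyclisation is needed. No stereocentre is created: C1, C4 and C5 are spectators, the C9=C10 geometry is carried over because alkenyllithiums are configurationally stable and the acyl group takes the place of bromine with retention, and Z-C6=C7 is not touched. The step needs chemoselectivity for the lactone carbonyl over the senecioate, which the 1,3-proximity enforced by the ring should secure, and for acyl transfer over β-elimination of the carboxylate to an allene, which the very low barrier of carbonyl addition at low temperature should secure. The driving force is the exchange of a vinyllithium and an ester for a lithium alkoxide and a cross-conjugated dienone.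

Step 17
Reactants: 29 triethylsilyl ether of the target
Product: 30 target, (2Z,5S,6Z,8S,9R,10Z)-9-hydroxy-2-(hydroxymethyl)-5,9-dimethyl-5-(4-methylpent-3-en-1-yl)-1-oxocycloundeca-2,6,10-trien-8-yl 3-methylbut-2-enoate
Conditions: HF·pyridine, pyridine, THF, 0 °C to rt
Reagents that add atoms: none
Why: Fluoride-mediated cleavage of the tertiary triethylsilyl ether under buffered, weakly acidic conditions that should spare the senecioate, the primary allylic alcohol and the cross-conjugated dienone.

**Compound list**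

1 | geraniol, (2E)-3,7-dimethylocta-2,6-dien-1-ol | CC(C)=CCC/C(C)=C/CO | starting material
2 | geranyl diethyl phosphate | CC(C)=CCC/C(C)=C/COP(=O)(OCC)OCC | intermediate
3 | ethynyltrimethylsilane | C#C[Si](C)(C)C | starting material
4 | diisobutyl[(trimethylsilyl)ethynyl]aluminium (alkynylalane, not isolated) | CC(C)C[Al](CC(C)C)C#C[Si](C)(C)C | intermediate
5 | (3S)-3-ethenyl-3,7-dimethyl-1-(trimethylsilyl)oct-6-en-1-yne | CC(C)=CCC[C@](C=C)(C)C#C[Si](C)(C)C | intermediate
6 | 9-[(3R)-3,7-dimethyl-3-[(trimethylsilyl)ethynyl]oct-6-en-1-yl]-9-borabicyclo[3.3.1]nonane (borane adduct, not isolated) | CC(C)=CCC[C@](CCB1C2CCCC1CCC2)(C)C#C[Si](C)(C)C | intermediate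
7 | (3S)-3,7-dimethyl-3-[(trimethylsilyl)ethynyl]oct-6-en-1-ol (not isolated) | CC(C)=CCC[C@](CCO)(C)C#C[Si](C)(C)C | intermediate
8 | (3S)-3-ethynyl-3,7-dimethyloct-6-en-1-ol | CC(C)=CCC[C@](CCO)(C)C#C | intermediate
9 | (3S)-3-ethynyl-3,7-dimethyloct-6-enal | CC(C)=CCC[C@](CC=O)(C)C#C | intermediate
10 | ethyl (triphenylphosphoranylidene)acetate | CCOC(=O)C=P(c1ccccc1)(c1ccccc1)c1ccccc1 | starting material
11 | ethyl bromo(triphenylphosphoranylidene)acetate (bromo ylide, not isolated) | CCOC(=O)C(Br)=P(c1ccccc1)(c1ccccc1)c1ccccc1 | intermediate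
12 | ethyl (2Z,5S)-2-bromo-5-ethynyl-5,9-dimethyldeca-2,8-dienoate | CC(C)=CCC[C@](C/C=C(\Br)C(=O)OCC)(C)C#C | intermediate
13 | (2Z,5S)-2-bromo-5-ethynyl-5,9-dimethyldeca-2,8-dien-1-ol | CC(C)=CCC[C@](C/C=C(\Br)CO)(C)C#C | intermediate
14 | (diphenoxyphosphoryl)acetic acid | OC(=O)CP(=O)(Oc1ccccc1)Oc1ccccc1 | starting material
15 | (2Z,5S)-2-bromo-5-ethynyl-5,9-dimethyldeca-2,8-dien-1-yl (diphenoxyphosphoryl)acetate | CC(C)=CCC[C@](C/C=C(\Br)COC(=O)CP(=O)(Oc1ccccc1)Oc1ccccc1)(C)C#C | intermediate
16 | prop-2-yn-1-ol | C#CCO | starting material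
17 | dimethylaluminium (2E)-3-(dimethylalumanyl)-2-methylprop-2-en-1-olate (alkenylalane, not isolated) | C[Al](C)OC/C(C)=C/[Al](C)C | intermediate
18 | (2E)-3-iodo-2-methylprop-2-en-1-ol | OC/C(C)=C/I | intermediate
19 | enynol, (2Z,5S)-2-bromo-5-[(3E)-5-hydroxy-4-methylpent-3-en-1-yn-1-yl]-5,9-dimethyldeca-2,8-dien-1-yl (diphenoxyphosphoryl)acetate | CC(C)=CCC[C@](C/C=C(\Br)COC(=O)CP(=O)(Oc1ccccc1)Oc1ccccc1)(C)C#C/C=C(\C)CO | intermediate
20 | epoxy alcohol, (2Z,5S)-2-bromo-5-{[(2R,3R)-3-(hydroxymethyl)-3-methyloxiran-2-yl]ethynyl}-5,9-dimethyldeca-2,8-dien-1-yl (diphenoxyphosphoryl)acetate | CC(C)=CCC[C@](C/C=C(\Br)COC(=O)CP(=O)(Oc1ccccc1)Oc1ccccc1)(C)C#C[C@H]1O[C@]1(C)CO | intermediate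
21 | 3-methylbut-2-enoic acid (senecioic acid) | CC(C)=CC(=O)O | starting material
22 | diol senecioate, (2Z,5S)-2-bromo-5-[(3S,4R)-4,5-dihydroxy-4-methyl-3-(3-methylbut-2-enoyloxy)pent-1-yn-1-yl]-5,9-dimethyldeca-2,8-dien-1-yl (diphenoxyphosphoryl)acetate | CC(C)=CCC[C@](C/C=C(\Br)COC(=O)CP(=O)(Oc1ccccc1)Oc1ccccc1)(C)C#C[C@H](OC(=O)C=C(C)C)[C@](C)(O)CO | intermediate
23 | bis(triethylsilyl) ether of 22 (O5 and O6 silylated; 3S,4R in the pentynyl unit) | CC(C)=CCC[C@](C/C=C(\Br)COC(=O)CP(=O)(Oc1ccccc1)Oc1ccccc1)(C)C#C[C@H](OC(=O)C=C(C)C)[C@](C)(O[Si](CC)(CC)CC)CO[Si](CC)(CC)CC | intermediate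
24 | Z-alkene, (2Z,5S)-2-bromo-5-[(1Z,3S,4R)-4-methyl-3-(3-methylbut-2-enoyloxy)-4,5-bis(triethylsilyloxy)pent-1-en-1-yl]-5,9-dimethyldeca-2,8-dien-1-yl (diphenoxyphosphoryl)acetate | CC(C)=CCC[C@](C/C=C(\Br)COC(=O)CP(=O)(Oc1ccccc1)Oc1ccccc1)(C)/C=C\[C@H](OC(=O)C=C(C)C)[C@](C)(O[Si](CC)(CC)CC)CO[Si](CC)(CC)CC | intermediate
25 | C6 aldehyde, (2Z,5S)-2-bromo-5-[(1Z,3S,4S)-4-methyl-3-(3-methylbut-2-enoyloxy)-5-oxo-4-(triethylsilyloxy)pent-1-en-1-yl]-5,9-dimethyldeca-2,8-dien-1-yl (diphenoxyphosphoryl)acetate | CC(C)=CCC[C@](C/C=C(\Br)COC(=O)CP(=O)(Oc1ccccc1)Oc1ccccc1)(C)/C=C\[C@H](OC(=O)C=C(C)C)[C@](C)(O[Si](CC)(CC)CC)C=O | intermediate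
26 | 13-membered lactone: C8 carboxylate of O9′; C9 bears Br (cis to C11); Z-C2=C3 and Z-C6=C7; C1 S, C4 S (senecioate), C5 R (OSiEt3) | CC(C)=CCC[C@]1(C)/C=C\[C@H](OC(=O)C=C(C)C)[C@](C)(O[Si](CC)(CC)CC)/C=C\C(=O)OC/C(Br)=C/C1 | intermediate
27 | vinyllithium from 26 (Li on C9 in place of Br, not isolated) | CC(C)=CCC[C@]1(C)/C=C\[C@H](OC(=O)C=C(C)C)[C@](C)(O[Si](CC)(CC)CC)/C=C\C(=O)OC/C([Li])=C/C1 | intermediate
28 | lithium oxetanolate: C8 bonded to C9, O9′ and OLi; oxetane fused to the 11-membered ring (not isolated) | CC(C)=CCC[C@]1(C)/C=C\[C@H](OC(=O)C=C(C)C)[C@](C)(O[Si](CC)(CC)CC)/C=C\C2(O[Li])OC/C2=C/C1 | intermediate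
29 | O5-triethylsilyl ether of the target | CC(C)=CCC[C@]1(C)/C=C\[C@H](OC(=O)C=C(C)C)[C@](C)(O[Si](CC)(CC)CC)/C=C\C(=O)/C(CO)=C\C1 | intermediate
30 | target, (2Z,5S,6Z,8S,9R,10Z)-9-hydroxy-2-(hydroxymethyl)-5,9-dimethyl-5-(4-methylpent-3-en-1-yl)-1-oxocycloundeca-2,6,10-trien-8-yl 3-methylbut-2-enoate | CC(C)=CCC[C@]1(C)/C=C\[C@H](OC(=O)C=C(C)C)[C@](C)(O)/C=C\C(=O)/C(CO)=C\C1 | target

**Step count and risks**

Total: 17 steps. Longest linear sequence: 16 steps (steps 1–7 and 9–17, from geraniol); step 8 is a one-step side branch.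

Steps most likely to fail:

1. Step 16 (proposed new method). The 2-lithioallyl ester may lose its carboxylate by β-elimination (allene formation with ring opening), t-BuLi may add to an ester carbonyl before exchange is complete, or the vinyllithium may be quenched by proton transfer from the senecioate. The fallback sets out from 26 and returns at 30, and closes the carbocycle by a chromium-mediated aldehyde addition instead of the acyl shift. The lactone is opened at its less hindered carbonyl with Me(MeO)NH·HCl and i-PrMgCl (THF, −20 °C) to the hydroxy Weinreb amide F1. The primary alcohol is silylated (TESCl, imidazole) to the silyl ether F2. Cp2Zr(H)Cl reduces the amide to the Z-enal F3 without touching the esters. An intramolecular Nozaki–Hiyama–Kishi reaction (CrCl2, cat. NiCl2, DMSO, high dilution), which tolerates esters, closes the 11-membered ring at C8–C9 to the bis-allylic alcohol F4 (both C8 epimers are usable). Dess–Martin oxidation gives the dienone bis-silyl ether F5, and HF·pyridine removes both silyl groups to give 30.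

2. Step 11. The carboxylate may attack the tertiary epoxide carbon C5, the senecioyl group may migrate from O4 to the primary O6 within the titanium chelate, or the phosphonoacetate may transesterify. The fallback sets out from 20 and returns at 23, and replaces chelation control by steric control on a substrate with no free hydroxyl. The primary alcohol is silylated (TESCl, imidazole) to the epoxy silyl ether F6. The epoxide is then opened by SN2 attack at the secondary propargylic carbon with cesium 3-methylbut-2-enoate (from 21 and Cs2CO3, buffered with excess 21) in DMF at 60–80 °C, where the tertiary carbon cannot compete, giving the hydroxy ester F7 with the same inversion at C4. TESOTf and 2,6-lutidine then give 23.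

3. Step 13. Hydrogenolysis of the alkenyl C–Br bond or of the allylic ester, stalling at the hindered alkyne, or over-reduction may occur. The fallback sets out from 15 and returns at 24, and builds the Z-alkene by stereoretentive cross-coupling instead of hydrogenation. Rhodium-catalysed trans-hydroboration of the terminal alkyne ([Rh(cod)Cl]2, P(i-Pr)3, pinacolborane, Et3N) gives the (Z)-alkenylboronate F8. Suzuki–Miyaura coupling with 18 (Pd(PPh3)4, K3PO4, THF/H2O, rt) gives the (2E,4Z)-dienol F9. Sharpless epoxidation with D-(−)-diisopropyl tartrate gives the vinyl epoxide F10, and Ti(OiPr)4 with 21 gives the diol senecioate F11. TESOTf and 2,6-lutidine then give 24.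

Further compounds
F1 | step 16 | hydroxy Weinreb amide from opening of 26 (free C9′ alcohol, C9 bromide, Z-C6=C7 N-methoxy-N-methylamide) | CC(C)=CCC[C@](C/C=C(\Br)CO)(C)/C=C\[C@H](OC(=O)C=C(C)C)[C@](C)(O[Si](CC)(CC)CC)/C=C\C(=O)N(C)OC
F2 | step 16 | O9′-triethylsilyl ether of F1 | CC(C)=CCC[C@](C/C=C(\Br)CO[Si](CC)(CC)CC)(C)/C=C\[C@H](OC(=O)C=C(C)C)[C@](C)(O[Si](CC)(CC)CC)/C=C\C(=O)N(C)OC
F3 | step 16 | Z-enal (C8 aldehyde) with C9 bromide | CC(C)=CCC[C@](C/C=C(\Br)CO[Si](CC)(CC)CC)(C)/C=C\[C@H](OC(=O)C=C(C)C)[C@](C)(O[Si](CC)(CC)CC)/C=C\C=O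
F4 | step 16 | 11-membered bis-allylic alcohol (C8–OH, epimer mixture; O5 and O9′ silylated) | CC(C)=CCC[C@]1(C)/C=C\[C@H](OC(=O)C=C(C)C)[C@](C)(O[Si](CC)(CC)CC)/C=C\C(O)/C(CO[Si](CC)(CC)CC)=C\C1
F5 | step 16 | bis(triethylsilyl) ether of the target (O5 and O9′) | CC(C)=CCC[C@]1(C)/C=C\[C@H](OC(=O)C=C(C)C)[C@](C)(O[Si](CC)(CC)CC)/C=C\C(=O)/C(CO[Si](CC)(CC)CC)=C\C1
F6 | step 11 | O6-triethylsilyl ether of epoxy alcohol 20 | CC(C)=CCC[C@](C/C=C(\Br)COC(=O)CP(=O)(Oc1ccccc1)Oc1ccccc1)(C)C#C[C@H]1O[C@]1(C)CO[Si](CC)(CC)CC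
F7 | step 11 | C4 senecioate with free tertiary O5–H and O6-triethylsilyl ether | CC(C)=CCC[C@](C/C=C(\Br)COC(=O)CP(=O)(Oc1ccccc1)Oc1ccccc1)(C)C#C[C@H](OC(=O)C=C(C)C)[C@](C)(O)CO[Si](CC)(CC)CC
F8 | step 13 | (Z)-alkenyl pinacolboronate from 15 (boron on C3, cis to C1) | CC(C)=CCC[C@](C/C=C(\Br)COC(=O)CP(=O)(Oc1ccccc1)Oc1ccccc1)(C)/C=C\B1OC(C)(C)C(C)(C)O1
F9 | step 13 | (2E,4Z)-dienol (Z-C2=C3, E-C4=C5, free C6 alcohol) | CC(C)=CCC[C@](C/C=C(\Br)COC(=O)CP(=O)(Oc1ccccc1)Oc1ccccc1)(C)/C=C\C=C(/C)CO
F10 | step 13 | vinyl epoxide, (2R,3R)-epoxy alcohol with Z-C2=C3 | CC(C)=CCC[C@](C/C=C(\Br)COC(=O)CP(=O)(Oc1ccccc1)Oc1ccccc1)(C)/C=C\[C@H]1O[C@]1(C)CO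
F11 | step 13 | diol senecioate with Z-C2=C3 (C4 S, C5 R) | CC(C)=CCC[C@](C/C=C(\Br)COC(=O)CP(=O)(Oc1ccccc1)Oc1ccccc1)(C)/C=C\[C@H](OC(=O)C=C(C)C)[C@](C)(O)CO
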